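## The problem

The target is a (2S,4R)-flavan-4-ol: a chroman (rings A and C) with a 4-hydroxyphenyl group (ring B) at C2 and a hydroxyl at C4, the two lying on opposite faces of ring C (2,4-trans). Ring A is a phloroglucinol nucleus whose three oxygens must end up different: O1 in the ring, a free 5-hydroxyl and a 7-methyl ether. Its C8, flanked by O1 and the 7-methoxy group, carries a prenyl chain that must not appear at C6. The two stereocentres are 1,3-related. Once C2 is fixed, its equatorial aryl group steers a small hydride at C4 to the 2,4-cis alcohol, so the trans arrangement must be reached by inversion, and C2 itself has no neighbour to control it and needs a catalyst. The 4-hydroxyl is a benzylic alcohol on a ring with oxygen at both ortho positions and at the para position, so it ionises under mild acid and, beside a free 5-hydroxyl, can leave through an ortho-quinone methide. The prenyl double bond rules out hydrogenolysis, strong acids and electrophilic halogen once it is in place, and any 2-arylchroman-4-one stage can ring-open under base, which erases C2. A short assembly is possible because C4 is a single carbon between C4a and C3 while O1 sits on the ring A carbon next to C4a: an ortho-iodophenol derivative supplies O1 and C4a, carbon monoxide supplies C4, and a terminal arylacetylene supplies C3, C2 and ring B.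

## Retrosynthesis

**End game (24 to 21).** Target 24 is taken back to its bis-silyl ether 23 (two O–Si bonds), 23 to the 2,4-trans benzoate 22 (acyl C–O bond), and 22 to the 2,4-cis alcohol 21 by cutting the C4–O bond with inversion. A direct trans-selective reduction would be shorter, but a small hydride gives the cis alcohol under control from C2, so the inversion is accepted. The ester must be removed before the silyl groups, so that a 5-phenoxide never sits beside a leaving group at C4. The forward steps must avoid acid, and the Mitsunobu step must substitute and not eliminate.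

**Stereocentres (21 to 19).** Removing the C4–H bond of 21 gives flavanone 20, and removing the C2–H bond of 20 gives flavone 19, which has no stereocentre. Setting C2 by reduction of a flat precursor is preferred to carrying a chiral benzylic aryl ether through ring formation, where it could ionise or ring-open. The price is reliance on a catalyst-controlled conjugate reduction, which must deliver hydride to one face of C2 and protonate the enolate before it can expel O1.

**Oxygen differentiation (19 to 17).** The 5-silyl ether 19 comes from 5-hydroxyflavone 18, and 18 from the 5,7-dimethyl ether 17 by cutting the O5–CH3 bond. Only at the ketone stage does the C4 carbonyl single out the peri methoxy group by chelation. Doing this on the flavone, not on flavanone 20, keeps Lewis acid and heat away from the C2 stereocentre. It also allows a symmetric 3,5-dimethoxy ring A, so no early desymmetrisation is needed.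

**Ring C (17 to 8, 13 and 14).** Flavone 17 is cut at C4a–C4, C4–C3 and O1–C2, giving aryl iodide 8, alkyne 13 and carbon monoxide 14. Compared with a Friedel–Crafts closure at C4–C4a or a chalcone route, this cut needs neither strong acid nor strong base in the presence of the prenyl group. The carbon–iodine bond decides where C4 is attached, so the prenyl position is fixed beforehand. The three fragments are far simpler than 17, and the forward reaction must insert CO before the alkyne couples and must close the six-membered ring.

**Ring A fragment (8 to 1 and 3).** Acetate 8 is traced through the Claisen sequence (phenol 7, dienone 6) to the 1,1-dimethylallyl ether 5, cutting the C–C bond between the ring and the prenyl CH2. Ether 5 comes from the propargyl ether 4 (two C–H bonds), and 4 from iodophenol 2 and chloride 3 (O–C bond). Iodophenol 2 comes from 3,5-dimethoxyphenol 1 (C–I bond). Iodine goes in first because electrophilic iodine would attack a prenylphenol at the alkene. With one ortho carbon taken by iodine, the rearrangement can only deliver the chain to the other.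

**Ring B fragment (13 to 9 and 11).** Alkyne 13 comes from its C-silyl derivative 12 (C–Si bond), and 12 from aryl iodide 10 and ethynyltrimethylsilane 11 (aryl–alkynyl bond). Iodide 10 comes from 4-iodophenol 9 (O–Si bond). A triisopropylsilyl ether is chosen because it must survive amine, carbonate, Lewis acid and hydride before fluoride removes it.

## Roads not taken

**Alternative 1:** Ring C would be cut at the C3–C4 double bond and at O1–C2. An enantioselective iridium-catalysed allylic etherification would give the aryl 1-arylallyl ether A2, which carries an ortho 1-silyloxyvinyl group. The second-generation Grubbs catalyst would then close A2 to the cyclic silyl enol ether A1 with loss of ethylene.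
- Merits: C2 is set before ring closure by a reaction with a stronger record for high enantioselectivity than the conjugate reduction used here. The ring closes under neutral conditions, and unmasking the ketone needs no base.
- Weak points: in A1 the prenyl group is on O5 and C8 is bare. The chain would have to be moved from O5 to C8 by a Claisen–Cope sequence (heat or Eu(fod)3) on an enantioenriched chromanone, where C6 against C8 is not secured and C2 is exposed to ring opening. The electron-rich 1,1-disubstituted silyl enol ether is a reluctant metathesis partner, and the prenyl ether offers the ruthenium carbene a second alkene. The phenol needed for the etherification is hydrogen-bonded to an ortho acyl group and hindered.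
- Comparison: this road is better on enantiocontrol at C2, and the migration would free O5 without a demethylation. The chosen plan offers in return a prenyl position fixed before ring C exists and a stereocentre introduced only after all heating and Lewis acid steps are over.

**Alternative 2:** Ring C would be cut at C4–C4a. The chiral β-aryloxy acid A4 would be converted into its chloride and cyclised with SnCl4 to flavanone A3.
- Merits: the ether stereocentre of A4 would come from a Mitsunobu etherification at a benzylic carbinol made by asymmetric ketone hydrogenation, both well-established steps. The prenyl group is already on the right carbon, only one ortho position can be acylated, and the flavanone is reached without a flavone stage or a C2–C3 reduction. This road is shorter to the flavanone than the chosen plan.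
- Weak points: an acid chloride, HCl and SnCl4 would meet the prenyl alkene, which can add HCl or be acylated. The C2–O1 bond of A4 is a benzylic aryl ether β to the acylium centre, so it can ionise or eliminate to a cinnamoyl derivative and re-close without stereocontrol. The Mitsunobu etherification at an electron-rich benzylic carbinol can itself lose enantiopurity. The 5-O-demethylation would still have to be done on A3 with the stereocentre in place.
- Comparison: the chosen plan needs more steps after ring closure. In return, the prenyl group never meets a strong Lewis acid and C2 never passes through ionising conditions.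

**Alternative 3:** Ring C would be cut at O1–C2 and C3–C4 together. Salicylaldehyde A6 and HC(OMe)3 would give, under a chiral confined Brønsted acid, the 4-methoxy ortho-quinone methide A8. Its hetero-Diels–Alder reaction with 4-acetoxystyrene A7 would give the 4-methoxyflavan A5.
- Merits: this is the shortest road. Both ring bonds form in one convergent step, and C4 arrives at the alcohol oxidation level, with no detour through flavone and flavanone.
- Weak points: A6 is an ortho-prenylphenol, and a strong acid can cyclise it onto its own alkene. A5 is formed as either C4 epimer and as a methyl ether, so the hydroxyl would have to be installed by solvolysis through the benzylic cation, with C4 under thermodynamic control only. Enantiocontrol for a fully substituted quinone methide stabilised by three oxygens, with a bulky silyloxy group beside the reacting carbon, lies outside the shown scope of such catalysts. A7 can also polymerise under acid.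
- Comparison: this road wins clearly on step count and redox economy. The chosen plan offers in return reaction types with direct precedent on oxygenated, prenylated ring A systems, and a kinetic, substrate-controlled route to the C4 configuration.

Key step: step 8

Remark: the target is read as 2S,4R with the C4 hydroxyl trans to the C2 aryl group; the ligand antipode written in step 11 is assumed to deliver hydride to the C2 face that gives 2S, and the other antipode is used if the first run shows the opposite sense.

## Route

Step 1
Reactants: 1 3,5-dimethoxyphenol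
Product: 2 2-iodo-3,5-dimethoxyphenol
Conditions: NIS (1.0 equiv), CH2Cl2, −20 → 0 °C, dark
Reagents that add atoms: N-iodosuccinimide, O=C1CCC(=O)N1I
Why: Electrophilic aromatic iodination; the two equivalent carbons ortho to the hydroxyl (each para to a methoxy group) are less crowded than C4 between the two methoxy groups, so one equivalent of reagent should iodinate mainly at C2, and any minor isomer is removed by chromatography.

Step 2
Reactants: 2 2-iodo-3,5-dimethoxyphenol; 3 3-chloro-3-methylbut-1-yne
Product: 4 2-iodo-1,5-dimethoxy-3-[(2-methylbut-3-yn-2-yl)oxy]benzene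
Conditions: DBU, CuCl2·2H2O (cat.), MeCN, 0 °C
Reagents that add atoms: none
Why: Copper-catalysed propargylic O-alkylation of a phenol with a tertiary propargylic chloride; it runs at 0 °C under basic conditions, where the aryl iodide is inert.

Step 3
Reactants: 4 2-iodo-1,5-dimethoxy-3-[(2-methylbut-3-yn-2-yl)oxy]benzene
Product: 5 2-iodo-1,5-dimethoxy-3-[(2-methylbut-3-en-2-yl)oxy]benzene
Conditions: H2 (1 atm), Pd/CaCO3 poisoned with Pb(OAc)2 (Lindlar catalyst), quinoline, EtOAc, rt, stopped after 1 equiv H2
Reagents that add atoms: none
Why: Lindlar semihydrogenation of a terminal alkyne; the poisoned catalyst and quinoline should stop at the alkene and leave the aryl iodide alone.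

Step 4
Reactants: 5 2-iodo-1,5-dimethoxy-3-[(2-methylbut-3-en-2-yl)oxy]benzene
Product: 8 2-iodo-3,5-dimethoxy-6-(3-methylbut-2-en-1-yl)phenyl acetate, via Claisen dienone 6 (not isolated), via prenylphenol 7 (not isolated)
Conditions: Ac2O, N,N-diethylaniline, 130 °C; then DMAP (cat.), 60 °C
Reagents that add atoms: acetic anhydride, CC(=O)OC(C)=O
Why: Aromatic Claisen rearrangement; the [3,3] shift of the 1,1-dimethylallyl ether can only end productively at the one free ortho carbon, giving dienone 6, which tautomerises to phenol 7 with a linear prenyl group. Trapping 7 as its acetate in the same flask stops the ortho-prenylphenol from cyclising onto its alkene and provides the ester wanted in step 8.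

Step 5
Reactants: 9 4-iodophenol
Product: 10 (4-iodophenoxy)triisopropylsilane
Conditions: i-Pr3SiCl, imidazole, DMF, rt
Reagents that add atoms: chlorotriisopropylsilane, CC(C)[Si](Cl)(C(C)C)C(C)C
Why: Standard phenol silylation; the triisopropylsilyl ether is chosen over smaller silyl ethers for its resistance to amines and carbonate in steps 7 and 8.

Step 6
Reactants: 10 (4-iodophenoxy)triisopropylsilane; 11 ethynyltrimethylsilane
Product: 12 triisopropyl{4-[(trimethylsilyl)ethynyl]phenoxy}silane
Conditions: PdCl2(PPh3)2 (2 mol%), CuI (4 mol%), Et3N, THF, rt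
Reagents that add atoms: none
Why: Sonogashira coupling of an aryl iodide with a silyl-capped acetylene, which proceeds at room temperature.

Step 7
Reactants: 12 triisopropyl{4-[(trimethylsilyl)ethynyl]phenoxy}silane
Product: 13 (4-ethynylphenoxy)triisopropylsilane
Conditions: K2CO3 (cat.), MeOH/THF, rt
Reagents that add atoms: none
Why: Methoxide-mediated protodesilylation of the alkynyl–silicon bond, which is much faster than attack on the hindered aryl triisopropylsilyl ether.

Step 8
Reactants: 8 2-iodo-3,5-dimethoxy-6-(3-methylbut-2-en-1-yl)phenyl acetate; 13 (4-ethynylphenoxy)triisopropylsilane; 14 carbon monoxide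
Product: 17 5,7-dimethoxy-8-(3-methylbut-2-en-1-yl)-2-[4-(triisopropylsilyloxy)phenyl]-4H-chromen-4-one, via acetoxyaryl ynone 15 (not isolated), via hydroxyaryl enaminone 16 (not isolated)
Conditions: PdCl2(PPh3)2 (5 mol%), dppp (5 mol%), thiourea (5 mol%), DBU (2 equiv), dry Et2NH, CO (1 atm), 40 °C
Reagents that add atoms: none
Why: Divalent palladium is reduced in the flask to zerovalent palladium, which inserts into the C–I bond of 8; the acetate keeps the ring less electron-rich than a phenoxide would, so this oxidative addition and the CO insertion that follows are not held back. Amine-assisted transfer of the acetylide of 13 and reductive elimination form C4a–C4 and C4–C3 in ynone 15. Et2NH then adds to the ynone β-carbon and cleaves the aryl acetate, giving enaminone 16, whose phenol attacks the amine-bearing carbon and expels Et2NH, forming O1–C2 and closing ring C by a 6-endo addition–elimination. The closest known reaction type is the palladium-catalysed carbonylative annulation of ortho-iodophenol acetates with terminal arylacetylenes under CO in Et2NH. No stereocentre is formed. Two selectivities are needed: CO must insert before the alkyne is transferred, which the copper-free catalyst, the CO atmosphere and the capped phenol favour over direct coupling with 5-endo closure; and the ring must close 6-endo and not 5-exo onto the α-carbon, which the amine adduct secures by making C2 the only electrophilic carbon. The prenyl position is not at issue, because iodine marks C4a and the acetoxy oxygen marks O1 on a ring that already carries the chain at the future C8.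

Step 9
Reactants: 17 5,7-dimethoxy-8-(3-methylbut-2-en-1-yl)-2-[4-(triisopropylsilyloxy)phenyl]-4H-chromen-4-one
Product: 18 5-hydroxy-7-methoxy-8-(3-methylbut-2-en-1-yl)-2-[4-(triisopropylsilyloxy)phenyl]-4H-chromen-4-one
Conditions: MgI2·OEt2 (2 equiv), toluene, 80 °C; aq. NH4Cl
Reagents that add atoms: none
Why: Chelation-controlled aryl methyl ether cleavage; magnesium bridges the C4 carbonyl oxygen and O5, and iodide removes that methyl group by SN2, while the unchelated 7-methoxy group is left alone. No protic acid is generated, so the prenyl alkene and the silyl ether should survive.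

Step 10
Reactants: 18 5-hydroxy-7-methoxy-8-(3-methylbut-2-en-1-yl)-2-[4-(triisopropylsilyloxy)phenyl]-4H-chromen-4-one
Product: 19 7-methoxy-8-(3-methylbut-2-en-1-yl)-5-(triisopropylsilyloxy)-2-[4-(triisopropylsilyloxy)phenyl]-4H-chromen-4-one
Conditions: i-Pr3SiOTf, 2,6-lutidine, CH2Cl2, 0 °C → rt
Reagents that add atoms: triisopropylsilyl trifluoromethanesulfonate, CC(C)[Si](OS(=O)(=O)C(F)(F)F)(C(C)C)C(C)C
Why: Silylation of a hydrogen-bonded phenol with a silyl triflate, which is reactive enough to overcome the chelate. The bulky group is chosen so that it does not migrate to the C4 oxygen in step 12 and keeps O5 from assisting ionisation in step 13.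

Step 11
Reactants: 19 7-methoxy-8-(3-methylbut-2-en-1-yl)-5-(triisopropylsilyloxy)-2-[4-(triisopropylsilyloxy)phenyl]-4H-chromen-4-one
Product: 20 (2S)-7-methoxy-8-(3-methylbut-2-en-1-yl)-5-(triisopropylsilyloxy)-2-[4-(triisopropylsilyloxy)phenyl]chroman-4-one
Conditions: Cu(OAc)2·H2O (5 mol%), (S)-DTBM-SEGPHOS (5.5 mol%), (EtO)2MeSiH (3 equiv), t-BuOH (2 equiv), toluene, 0 °C → rt
Reagents that add atoms: none
Why: Copper hydride-catalysed asymmetric conjugate reduction of a chromone; the bisphosphine-bound copper hydride adds hydride to C2, the β-carbon, on the face selected by the chiral ligand, which sets the 2S centre. t-BuOH protonates the copper enolate at C3 at once, so it has no lifetime in which to expel the O1 aryloxide, and the isolated prenyl alkene is not a substrate for copper hydride.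

Step 12
Reactants: 20 (2S)-7-methoxy-8-(3-methylbut-2-en-1-yl)-5-(triisopropylsilyloxy)-2-[4-(triisopropylsilyloxy)phenyl]chroman-4-one
Product: 21 (2S,4S)-7-methoxy-8-(3-methylbut-2-en-1-yl)-5-(triisopropylsilyloxy)-2-[4-(triisopropylsilyloxy)phenyl]chroman-4-ol (2,4-cis)
Conditions: NaBH4, THF/MeOH, 0 °C
Reagents that add atoms: none
Why: Borohydride reduction of a flavanone; with the C2 aryl group equatorial on the half-chair, hydride attacks pseudo-axially and gives the equatorial 4S alcohol cis to the aryl group, under substrate control from C2. Removing the ketone also ends the risk of ring opening at C2.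

Step 13
Reactants: 21 (2S,4S)-7-methoxy-8-(3-methylbut-2-en-1-yl)-5-(triisopropylsilyloxy)-2-[4-(triisopropylsilyloxy)phenyl]chroman-4-ol
Product: 22 (2S,4R)-7-methoxy-8-(3-methylbut-2-en-1-yl)-5-(triisopropylsilyloxy)-2-[4-(triisopropylsilyloxy)phenyl]chroman-4-yl benzoate (2,4-trans)
Conditions: PhCO2H, PPh3, DIAD, toluene, −20 → 0 °C
Reagents that add atoms: benzoic acid, OC(=O)c1ccccc1
Why: Mitsunobu inversion; benzoate displaces the activated C4 oxygen from the opposite face and gives the 4R ester, and even if the displacement takes on ion-pair character, pseudo-axial attack leads to the same trans isomer. The silylated O5 cannot open a quinone methide pathway, and the non-polar solvent and the moderately acidic benzoic acid are chosen to limit ionisation and to give an ester that does not solvolyse.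

Step 14
Reactants: 22 (2S,4R)-7-methoxy-8-(3-methylbut-2-en-1-yl)-5-(triisopropylsilyloxy)-2-[4-(triisopropylsilyloxy)phenyl]chroman-4-yl benzoate
Product: 23 (2S,4R)-7-methoxy-8-(3-methylbut-2-en-1-yl)-5-(triisopropylsilyloxy)-2-[4-(triisopropylsilyloxy)phenyl]chroman-4-ol (2,4-trans)
Conditions: i-Bu2AlH, CH2Cl2, −78 °C; aq. Rochelle salt
Reagents that add atoms: none
Why: Reductive ester cleavage at the acyl carbon; the C4–O bond is not touched, so the configuration is kept. The aprotic, non-acidic conditions neither ionise the benzylic position nor disturb the aryl silyl ethers.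

Step 15
Reactants: 23 (2S,4R)-7-methoxy-8-(3-methylbut-2-en-1-yl)-5-(triisopropylsilyloxy)-2-[4-(triisopropylsilyloxy)phenyl]chroman-4-ol
Product: 24 (2S,4R)-2-(4-hydroxyphenyl)-7-methoxy-8-(3-methylbut-2-en-1-yl)chromane-4,5-diol (2,4-trans)
Conditions: Bu4NF (2.2 equiv), THF, 0 °C; pH 7 phosphate buffer
Reagents that add atoms: none
Why: Fluoride cleavage of both aryl silyl ethers; C4 now bears only a hydroxyl, so the transient 5-phenoxide has no leaving group to expel. The neutral quench keeps the acid-labile benzylic alcohol intact.

## Compound list

1 | 3,5-dimethoxyphenol | COc1cc(O)cc(OC)c1 | starting material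
2 | 2-iodo-3,5-dimethoxyphenol | COc1cc(OC)c(I)c(O)c1 | intermediate
3 | 3-chloro-3-methylbut-1-yne | CC(C)(Cl)C#C | starting material
4 | 2-iodo-1,5-dimethoxy-3-[(2-methylbut-3-yn-2-yl)oxy]benzene | COc1cc(OC)c(I)c(OC(C)(C)C#C)c1 | intermediate
5 | 2-iodo-1,5-dimethoxy-3-[(2-methylbut-3-en-2-yl)oxy]benzene | COc1cc(OC)c(I)c(OC(C)(C)C=C)c1 | intermediate
6 | 2-iodo-3,5-dimethoxy-6-(3-methylbut-2-en-1-yl)cyclohexa-2,4-dien-1-one | COC1=CC(OC)=C(I)C(=O)C1CC=C(C)C | intermediate (not isolated)
7 | 2-iodo-3,5-dimethoxy-6-(3-methylbut-2-en-1-yl)phenol | COc1cc(OC)c(I)c(O)c1CC=C(C)C | intermediate (not isolated)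
8 | 2-iodo-3,5-dimethoxy-6-(3-methylbut-2-en-1-yl)phenyl acetate | COc1cc(OC)c(I)c(OC(C)=O)c1CC=C(C)C | intermediate
9 | 4-iodophenol | Oc1ccc(I)cc1 | starting material
10 | (4-iodophenoxy)triisopropylsilane | CC(C)[Si](Oc1ccc(I)cc1)(C(C)C)C(C)C | intermediate
11 | ethynyltrimethylsilane | C#C[Si](C)(C)C | starting material
12 | triisopropyl{4-[(trimethylsilyl)ethynyl]phenoxy}silane | CC(C)[Si](Oc1ccc(C#C[Si](C)(C)C)cc1)(C(C)C)C(C)C | intermediate
13 | (4-ethynylphenoxy)triisopropylsilane | C#Cc1ccc(O[Si](C(C)C)(C(C)C)C(C)C)cc1 | intermediate
14 | carbon monoxide | [C-]#[O+] | starting material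
15 | 3,5-dimethoxy-6-(3-methylbut-2-en-1-yl)-2-{3-[4-(triisopropylsilyloxy)phenyl]prop-2-ynoyl}phenyl acetate | COc1cc(OC)c(C(=O)C#Cc2ccc(O[Si](C(C)C)(C(C)C)C(C)C)cc2)c(OC(C)=O)c1CC=C(C)C | intermediate (not isolated)
16 | 3-(diethylamino)-1-[2-hydroxy-4,6-dimethoxy-3-(3-methylbut-2-en-1-yl)phenyl]-3-[4-(triisopropylsilyloxy)phenyl]prop-2-en-1-one | CCN(CC)C(=CC(=O)c1c(O)c(CC=C(C)C)c(OC)cc1OC)c1ccc(O[Si](C(C)C)(C(C)C)C(C)C)cc1 | intermediate (not isolated)
17 | 5,7-dimethoxy-8-(3-methylbut-2-en-1-yl)-2-[4-(triisopropylsilyloxy)phenyl]-4H-chromen-4-one | COc1cc(OC)c2c(c1CC=C(C)C)OC(c1ccc(O[Si](C(C)C)(C(C)C)C(C)C)cc1)=CC2=O | intermediate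
18 | 5-hydroxy-7-methoxy-8-(3-methylbut-2-en-1-yl)-2-[4-(triisopropylsilyloxy)phenyl]-4H-chromen-4-one | COc1cc(O)c2c(c1CC=C(C)C)OC(c1ccc(O[Si](C(C)C)(C(C)C)C(C)C)cc1)=CC2=O | intermediate
19 | 7-methoxy-8-(3-methylbut-2-en-1-yl)-5-(triisopropylsilyloxy)-2-[4-(triisopropylsilyloxy)phenyl]-4H-chromen-4-one | COc1cc(O[Si](C(C)C)(C(C)C)C(C)C)c2c(c1CC=C(C)C)OC(c1ccc(O[Si](C(C)C)(C(C)C)C(C)C)cc1)=CC2=O | intermediate
20 | (2S)-7-methoxy-8-(3-methylbut-2-en-1-yl)-5-(triisopropylsilyloxy)-2-[4-(triisopropylsilyloxy)phenyl]chroman-4-one | COc1cc(O[Si](C(C)C)(C(C)C)C(C)C)c2c(c1CC=C(C)C)O[C@H](c1ccc(O[Si](C(C)C)(C(C)C)C(C)C)cc1)CC2=O | intermediate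
21 | (2S,4S)-7-methoxy-8-(3-methylbut-2-en-1-yl)-5-(triisopropylsilyloxy)-2-[4-(triisopropylsilyloxy)phenyl]chroman-4-ol | COc1cc(O[Si](C(C)C)(C(C)C)C(C)C)c2c(c1CC=C(C)C)O[C@H](c1ccc(O[Si](C(C)C)(C(C)C)C(C)C)cc1)C[C@@H]2O | intermediate
22 | (2S,4R)-7-methoxy-8-(3-methylbut-2-en-1-yl)-5-(triisopropylsilyloxy)-2-[4-(triisopropylsilyloxy)phenyl]chroman-4-yl benzoate | COc1cc(O[Si](C(C)C)(C(C)C)C(C)C)c2c(c1CC=C(C)C)O[C@H](c1ccc(O[Si](C(C)C)(C(C)C)C(C)C)cc1)C[C@H]2OC(=O)c1ccccc1 | intermediate
23 | (2S,4R)-7-methoxy-8-(3-methylbut-2-en-1-yl)-5-(triisopropylsilyloxy)-2-[4-(triisopropylsilyloxy)phenyl]chroman-4-ol | COc1cc(O[Si](C(C)C)(C(C)C)C(C)C)c2c(c1CC=C(C)C)O[C@H](c1ccc(O[Si](C(C)C)(C(C)C)C(C)C)cc1)C[C@H]2O | intermediate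
24 | (2S,4R)-2-(4-hydroxyphenyl)-7-methoxy-8-(3-methylbut-2-en-1-yl)chromane-4,5-diol (4,5,4'-trihydroxy-7-methoxy-8-prenylflavan) | COc1cc(O)c2c(c1CC=C(C)C)O[C@H](c1ccc(O)cc1)C[C@H]2O | target

## Step count and least certain steps

Total: 15 steps. Longest linear sequence: 12 steps (steps 1–4 and 8–15 from 3,5-dimethoxyphenol 1); the alkyne branch (steps 5–7) is 3 steps.

**Step 8 (key step).** The alkyne may be transferred before CO inserts on this hindered, electron-rich iodide, giving direct coupling followed by 5-endo closure, or the sequence may stall before deacetylation and ring closure. Fallback: the acyl carbon is brought in as a preformed amide instead of CO.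
- Alkyne 13 is lithiated (n-BuLi, THF, −78 °C) and treated with N-methoxy-N-methylcarbamoyl chloride to give N-methoxy-N-methyl-3-[4-(triisopropylsilyloxy)phenyl]prop-2-ynamide F1.
- Acetate 8 is methanolysed (K2CO3, MeOH, rt) to phenol 7, which is deprotonated (NaH, THF), subjected to iodine–lithium exchange (n-BuLi, −78 °C) and added to F1. This gives 1-[2-hydroxy-4,6-dimethoxy-3-(3-methylbut-2-en-1-yl)phenyl]-3-[4-(triisopropylsilyloxy)phenyl]prop-2-yn-1-one F2.
- Et2NH in EtOH at rt then closes F2 in the 6-endo sense.
- The fallback sets out from 8 and 13 and returns at flavone 17.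

**Step 11.** Facial selectivity or turnover may be poor on a 2-arylchromone with a bulky peri substituent, the copper enolate may ring-open by loss of the O1 aryloxide, or the ketone may be reduced further. Fallback: racemic reduction followed by a kinetic resolution.
- Flavone 19 is reduced with an achiral copper hydride (Cu(OAc)2·H2O, 1,2-bis(diphenylphosphino)benzene, polymethylhydrosiloxane, t-BuOH, toluene) to racemic 7-methoxy-8-(3-methylbut-2-en-1-yl)-5-(triisopropylsilyloxy)-2-[4-(triisopropylsilyloxy)phenyl]chroman-4-one F3.
- Asymmetric transfer hydrogenation with RhCl(Cp*)(TsDPEN) in HCO2H/Et3N, using the diamine antipode that reduces the 2S ketone faster, converts that enantiomer directly into cis alcohol 21.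
- The (2R)-ketone F4 is left behind and can be separated, so at most half of the material is used per pass.
- The fallback sets out from 19 and returns at 21.

**Step 13.** The activated C4 oxygen sits on a trioxygenated benzylic carbon and may ionise, leading to elimination into ring C or to loss of stereochemical fidelity. Fallback: thermodynamic epimerisation instead of SN2 inversion.
- Cis alcohol 21 is treated with a catalytic amount of camphorsulfonic acid in THF/H2O at 0 °C to rt.
- Reversible ionisation at C4 and pseudo-axial return of water should lead to the 2,4-trans alcohol, in which the hydroxyl escapes the peri contact with the 5-silyloxy group. This is the known acid-catalysed C4 epimerisation of flavan-4-ols.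
- The fallback sets out from 21 and returns at 23; it makes no compound outside the list (F0).

**Step 1.** Iodination may occur at C4 or twice. Fallback: directed ortho-metalation.
- Phenol 1 is converted (MeOCH2Cl, i-Pr2NEt, CH2Cl2) into 1,3-dimethoxy-5-(methoxymethoxy)benzene F5.
- Lithiation (n-BuLi, THF, 0 °C) at the carbon between the acetal oxygen and a methoxy group, then I2 at −78 °C, gives 2-iodo-1,5-dimethoxy-3-(methoxymethoxy)benzene F6.
- HCl in MeOH at rt then removes the acetal.
- The fallback sets out from 1 and returns at 2.

**Step 3.** Hydrogenation may run on to the saturated ether, or the C–I bond may be hydrogenolysed on palladium. The same fallback also covers fragmentation of the tertiary ether in step 4. Fallback: direct ortho C-prenylation.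
- The sodium salt of 2 (NaH, toluene) is alkylated with 1-bromo-3-methylbut-2-ene at rt. In the non-polar medium this goes at the only free ortho carbon and gives phenol 7.
- Acetylation (Ac2O, pyridine) then gives 8.
- The fallback sets out from 2 and returns at 8; it makes no compound outside the list (F0).

## Further compounds

F1 | step 8 | N-methoxy-N-methyl-3-[4-(triisopropylsilyloxy)phenyl]prop-2-ynamide | CON(C)C(=O)C#Cc1ccc(O[Si](C(C)C)(C(C)C)C(C)C)cc1
F2 | step 8 | 1-[2-hydroxy-4,6-dimethoxy-3-(3-methylbut-2-en-1-yl)phenyl]-3-[4-(triisopropylsilyloxy)phenyl]prop-2-yn-1-one | COc1cc(OC)c(C(=O)C#Cc2ccc(O[Si](C(C)C)(C(C)C)C(C)C)cc2)c(O)c1CC=C(C)C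
F3 | step 11 | racemic 7-methoxy-8-(3-methylbut-2-en-1-yl)-5-(triisopropylsilyloxy)-2-[4-(triisopropylsilyloxy)phenyl]chroman-4-one | COc1cc(O[Si](C(C)C)(C(C)C)C(C)C)c2c(c1CC=C(C)C)OC(c1ccc(O[Si](C(C)C)(C(C)C)C(C)C)cc1)CC2=O
F4 | step 11 | (2R)-7-methoxy-8-(3-methylbut-2-en-1-yl)-5-(triisopropylsilyloxy)-2-[4-(triisopropylsilyloxy)phenyl]chroman-4-one | COc1cc(O[Si](C(C)C)(C(C)C)C(C)C)c2c(c1CC=C(C)C)O[C@@H](c1ccc(O[Si](C(C)C)(C(C)C)C(C)C)cc1)CC2=O
F0 | step 13 | none | none
F5 | step 1 | 1,3-dimethoxy-5-(methoxymethoxy)benzene | COCOc1cc(OC)cc(OC)c1
F6 | step 1 | 2-iodo-1,5-dimethoxy-3-(methoxymethoxy)benzene | COCOc1cc(OC)cc(OC)c1I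
F0 | step 3 | none | none
A1 | alternative 1 | (2S)-4-(tert-butyldimethylsilyloxy)-7-methoxy-5-(3-methylbut-2-enyloxy)-2-[4-(tert-butyldimethylsilyloxy)phenyl]-2H-chromene | COc1cc(OCC=C(C)C)c2c(c1)O[C@H](c1ccc(O[Si](C)(C)C(C)(C)C)cc1)C=C2O[Si](C)(C)C(C)(C)C
A2 | alternative 1 | tert-butyl{4-[(1S)-1-{2-[1-(tert-butyldimethylsilyloxy)vinyl]-5-methoxy-3-(3-methylbut-2-enyloxy)phenoxy}prop-2-en-1-yl]phenoxy}dimethylsilane | COc1cc(OCC=C(C)C)c(C(=C)O[Si](C)(C)C(C)(C)C)c(c1)O[C@@H](C=C)c1ccc(O[Si](C)(C)C(C)(C)C)cc1
A3 | alternative 2 | (2S)-5,7-dimethoxy-8-(3-methylbut-2-enyl)-4'-pivaloyloxyflavanone | COc1cc(OC)c2c(c1CC=C(C)C)O[C@H](c1ccc(OC(=O)C(C)(C)C)cc1)CC2=O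
A4 | alternative 2 | (3S)-3-[3,5-dimethoxy-2-(3-methylbut-2-enyl)phenoxy]-3-(4-pivaloyloxyphenyl)propanoic acid | COc1cc(OC)cc(O[C@@H](CC(=O)O)c2ccc(OC(=O)C(C)(C)C)cc2)c1CC=C(C)C
A5 | alternative 3 | (2S)-2-(4-acetoxyphenyl)-4,7-dimethoxy-8-(3-methylbut-2-enyl)-5-(triisopropylsilyloxy)chromane, C4 unassigned | COc1cc(O[Si](C(C)C)(C(C)C)C(C)C)c2c(c1CC=C(C)C)O[C@H](c1ccc(OC(C)=O)cc1)CC2OC
A6 | alternative 3 | 2-hydroxy-4-methoxy-3-(3-methylbut-2-enyl)-6-(triisopropylsilyloxy)benzaldehyde | COc1cc(O[Si](C(C)C)(C(C)C)C(C)C)c(C=O)c(O)c1CC=C(C)C
A7 | alternative 3 | 4-acetoxystyrene | C=Cc1ccc(OC(C)=O)cc1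
A8 | alternative 3 | 3-methoxy-6-(methoxymethylidene)-2-(3-methylbut-2-enyl)-5-(triisopropylsilyloxy)cyclohexa-2,4-dien-1-one | COC=C1C(=O)C(CC=C(C)C)=C(OC)C=C1O[Si](C(C)C)(C(C)C)C(C)C
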